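J faded slowly in these flasks, over days, so I looked for its end in the last readings and not in its early fall.

| flask | Z | L | G | remark | time |
|---|---|---|---|---|---|
| Wednesday's | 1 M | 0.47 M | 2 mM | run made earlier |  |
| Sunday's | 1 M | 1 M | 2 mM | run made earlier |  |
| flask | 1.0 M | 0.700 M | 2.0 mM |  | 8.0 d |

| run | time / d | E / % | J / % |
|---|---|---|---|
| Wednesday's | 0.625 | 8.3 | 9.1 |
| Wednesday's | 1.25 | 11.1 | 6.7 |
| Wednesday's | 2.08 | 12.3 | 4.0 |
| Wednesday's | 3.00 | 14.6 | 1.6 |
| Wednesday's | 4.00 | 16.4 | 2.6 |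
| Wednesday's | 5.00 | 17.7 | 0.9 |
| Sunday's | 0.250 | 7.5 | 12.6 |
| Sunday's | 0.833 | 13.1 | 11.1 |
| Sunday's | 1.25 | 16.5 | 8.6 |
| Sunday's | 2.08 | 21.1 | 4.2 |
| Sunday's | 3.00 | 22.0 | 2.2 |
| Sunday's | 4.00 | 20.6 | 0.8 |
| Sunday's | 5.00 | 21.9 | 0.1 |

(each reading ± 1 percentage point)

- the numbers in the tables scatter by 1 percentage point (one standard deviation)
- steps that have been proposed: Z + L <-> J; Z + L <-> E; J + G <-> E + G; 2 G <-> D; 2 L -> Q

- ratio of E to J at 40 min
- ratio of E to J at 8.0 d

Z and L give J and E, and J turns into E over G. Both steps from Z and L are proposed as reversible, so J need not fade to nothing: the end could lie under thermodynamic rather than kinetic control.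

The last two readings of each run averaged 19.1% of E and 1.10% of J. That gave 17.4 for the late ratio, mean E over mean J at the end of the readings. Mean J carried a scatter of 0.5 percentage points, so the late ratio spanned 12.0 to 31.9, and I expected the flask's ratio at 8.0 d within that span.

The forecast gave 0.35 at 40 min and 150 at 8.0 d, higher than my span, and it added that “the ratio is very uncertain”.

The flask gave 0.438 at 40 min and 29.0 at 8.0 d, which is less than the top of the span and more than the late ratio of 17.4.

    Z + L ⇌ J (K = 1.90 M⁻¹, k = 2.22 × 10⁻⁵ M⁻¹ s⁻¹)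
    Z + L ⇌ E (K = 65.0 M⁻¹, k = 8.90 × 10⁻⁶ M⁻¹ s⁻¹)
    J + G ⇌ E + G, rate k3*[G]*[J] forward; the back reaction follows from the equilibrium constant (k = 0.0127 M⁻¹ s⁻¹)
    2 G ⇌ D (K = 6240 M⁻¹, k = 0.0787 M⁻¹ s⁻¹)
    2 L → Q (k = 8.22 × 10⁻⁵ M⁻¹ s⁻¹)

At 40 min part of the E in the flask had come straight from Z and L: the same run without that step, both ways, gave a ratio of 0.0222 at that time, not 0.438. At 8.00 d the flask still held 0.728% of J beside 21.1% of E. In the neighbour charged with 2.8 M of L, dividing its 31.5% of E by the late ratio of 17.4 gave 1.81% of J; it held 1.02%, a ratio of 31.0, less than the top of the span.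

The runs are simulated for an exercise.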